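**Retrosynthetic overview**
1. Ring half: nerylacetone 1 → triene ester 5 by HWE olefination, terminal SeO2 oxidation and a ligand-controlled SN2′ C-methylation that sets C3 and leaves the exo-methylene terminus (laboratory stand-in for the C-methyl transfer).
2. The only ring is closed at step 5, before the halves are joined: 5 → 6 forms C2–C7 from the methylated terminus and ends by loss of H from the C6 methyl group (exocyclic methylene). These are the bond changes of the natural closure, run as a one-electron version triggered by hydrogen-atom transfer (HAT). The 6Z alkene plus the C3 methyl fix the trans ring; 6 → allylic phosphate 8.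
3. Open-chain half: (2E,6E)-farnesyl acetate 9 → alkyne 17 (mirror-image SN2′ methylation for C20, Ru–BINAP hydrogenation for C13, aldehyde → alkyne).
4. Key disconnection C10–C11: enantioselective NHC–Cu SN2′ union of 8 with the E-alkenylalane 18 made from 17 gives target 19 and creates the vinyl-bearing quaternary C10 (a 1′–3 type coupling of two C15-derived halves).
5. Target locants: ring = C2 (CMe2), C3 (CHMe), C4, C5, C6 (C=CH2), C7 (CH); C8, C9; quaternary C10; C11=C12; C13 and C20 methine stereocentres.

Assumption: nerylacetone (5Z) and (2E,6E)-farnesyl acetate are bought as single geometric isomers; within each step the locants are those of the compound named there.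

**Step 1**
Reactants: 1 nerylacetone, (5Z)-6,10-dimethylundeca-5,9-dien-2-one
Product: 2 ethyl (2E,6Z)-3,7,11-trimethyldodeca-2,6,10-trienoate
Conditions: (EtO)2P(O)CH2CO2Et (1.3 equiv), NaH (1.25 equiv), THF, 0 to 25 °C; aq NH4Cl; SiO2 (2Z isomer removed)
Reagents that add atoms: triethyl phosphonoacetate, CCOC(=O)CP(=O)(OCC)OCC
Why: Horner–Wadsworth–Emmons olefination of the methyl ketone gives the β,β-disubstituted enoate mainly as the 2E isomer (about 4:1; the 2Z isomer is removed on silica) and does not touch the 6Z alkene.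

**Step 2**
Reactants: 2 ethyl (2E,6Z)-3,7,11-trimethyldodeca-2,6,10-trienoate
Product: 3 ethyl (2E,6Z,10E)-12-hydroxy-3,7,11-trimethyldodeca-2,6,10-trienoate
Conditions: SeO2 (0.3 equiv), t-BuOOH (70% aq, 3 equiv), salicylic acid (0.1 equiv), CH2Cl2, 20 °C
Reagents that add atoms: selenium dioxide, O=[Se]=O (transfers the O and is re-formed by tert-butyl hydroperoxide, CC(C)(C)OO)
Why: SeO2 allylic oxidation (ene reaction then [2,3]-sigmatropic shift, Sharpless catalytic conditions) is selective for the E-methyl group of the terminal, most electron-rich trisubstituted alkene, the internal and the ester-conjugated alkenes reacting far more slowly.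

**Step 3**
Reactants: 3 ethyl (2E,6Z,10E)-12-hydroxy-3,7,11-trimethyldodeca-2,6,10-trienoate
Product: 4 ethyl (2E,6Z,10E)-12-chloro-3,7,11-trimethyldodeca-2,6,10-trienoate
Conditions: PPh3 (1.2 equiv), Cl3CC(O)CCl3 (1.5 equiv), CH2Cl2, −20 to 0 °C
Reagents that add atoms: hexachloroacetone, ClC(Cl)(Cl)C(=O)C(Cl)(Cl)Cl
Why: Appel-type chlorination under Magid's PPh3/hexachloroacetone conditions converts the primary allylic alcohol into the chloride by SN2 displacement of the oxyphosphonium group, without allylic shift or E/Z scrambling.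

**Step 4**
Reactants: 4 ethyl (2E,6Z,10E)-12-chloro-3,7,11-trimethyldodeca-2,6,10-trienoate
Product: 5 ethyl (2E,6Z,10S)-3,7,10,11-tetramethyldodeca-2,6,11-trienoate
Conditions: MeMgBr (1.3 equiv, added over 1 h), Cu(O2CC4H3S) (copper thiophene-2-carboxylate, 3 mol %), chiral biphenol-based phosphoramidite (3.3 mol %, antipode giving 10S), CH2Cl2, −78 °C
Reagents that add atoms: methylmagnesium bromide, C[Mg]Br
Why: Cu-catalysed asymmetric allylic alkylation (SN2′) of the β-methyl-substituted allylic chloride places the methyl group on the γ-carbon and moves the alkene to the terminus, so the phosphoramidite–copper catalyst (antipode chosen for 10S) sets the methyl-bearing stereocentre and the isopropenyl group in one event, while the ester is inert to MeMgBr at −78 °C.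

**Step 5**
Reactants: 5 ethyl (2E,6Z,10S)-3,7,10,11-tetramethyldodeca-2,6,11-trienoate
Product: 6 ethyl (2E)-3-methyl-5-[(1S,3S)-2,2,3-trimethyl-6-methylidenecyclohexyl]pent-2-enoate
Conditions: [Co(C36H52N2O2)Cl] (3 mol %; C36H52N2O2 = (R,R)-N,N′-bis(3,5-di-tert-butylsalicylidene)cyclohexane-1,2-diaminate), PhSiH3 (6 mol %), benzene, 0.02 M, 22 °C, Ar
Reagents that add atoms: none
Why: Proposed new method: HAT from the Co–H species to the 1,1-disubstituted alkene gives the C11 tertiary radical (one-electron counterpart of the cation that C-methylation produces in the organism), which closes 6-endo onto C6 through a chair with the C10 methyl equatorial and, because of the 6Z geometry, the C5 chain axial (an axial methyl would clash 1,3-diaxially with that chain), so ring C1 is formed S and trans to the methyl; the ring radical then gives an H atom from its methyl group to divalent cobalt to leave the exocyclic methylene, and the electron-poor conjugated ester prevents a second ring closure; the closest known reaction types are the cobalt–salen/PhSiH3 HAT cycloisomerisation of dienes (Hofmann-type alkene termination) and the Cp2TiCl-mediated 6-endo radical cyclisation of epoxypolyprenes that ends in an exocyclic alkene.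

**Step 6**
Reactants: 6 ethyl (2E)-3-methyl-5-[(1S,3S)-2,2,3-trimethyl-6-methylidenecyclohexyl]pent-2-enoate
Product: 7 (2E)-3-methyl-5-[(1S,3S)-2,2,3-trimethyl-6-methylidenecyclohexyl]pent-2-en-1-ol
Conditions: i-Bu2AlH (2.5 equiv), CH2Cl2, −78 °C; aq KNaC4H4O6
Reagents that add atoms: none
Why: i-Bu2AlH 1,2-reduction of the conjugated ester gives the E-allylic alcohol; isolated alkenes and both ring stereocentres are untouched at −78 °C.

**Step 7**
Reactants: 7 (2E)-3-methyl-5-[(1S,3S)-2,2,3-trimethyl-6-methylidenecyclohexyl]pent-2-en-1-ol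
Product: 8 diethyl (2E)-3-methyl-5-[(1S,3S)-2,2,3-trimethyl-6-methylidenecyclohexyl]pent-2-en-1-yl phosphate
Conditions: (EtO)2P(O)Cl (1.3 equiv), pyridine, CH2Cl2, 0 °C
Reagents that add atoms: diethyl chlorophosphate, CCOP(=O)(Cl)OCC
Why: O-phosphorylation of the primary allylic alcohol installs the leaving group needed for copper-catalysed SN2′ substitution without disturbing the E-alkene.

**Step 8**
Reactants: 9 (2E,6E)-farnesyl acetate, (2E,6E)-3,7,11-trimethyldodeca-2,6,10-trien-1-yl acetate
Product: 10 (2E,6E,10E)-12-hydroxy-3,7,11-trimethyldodeca-2,6,10-trien-1-yl acetate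
Conditions: SeO2 (0.3 equiv), t-BuOOH (70% aq, 3 equiv), salicylic acid (0.1 equiv), CH2Cl2, 20 °C
Reagents that add atoms: selenium dioxide, O=[Se]=O (transfers the O and is re-formed by tert-butyl hydroperoxide, CC(C)(C)OO)
Why: The same SeO2 allylic oxidation as in step 2 attacks the E-methyl group of the terminal trisubstituted alkene first, the acetate-bearing alkene being deactivated.

**Step 9**
Reactants: 10 (2E,6E,10E)-12-hydroxy-3,7,11-trimethyldodeca-2,6,10-trien-1-yl acetate
Product: 11 (2E,6E,10E)-12-chloro-3,7,11-trimethyldodeca-2,6,10-trien-1-yl acetate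
Conditions: PPh3 (1.2 equiv), Cl3CC(O)CCl3 (1.5 equiv), CH2Cl2, −20 to 0 °C
Reagents that add atoms: hexachloroacetone, ClC(Cl)(Cl)C(=O)C(Cl)(Cl)Cl
Why: The same Appel-type (PPh3/hexachloroacetone) chlorination as in step 3 gives the unrearranged primary allylic chloride; the acetate is inert.

**Step 10**
Reactants: 11 (2E,6E,10E)-12-chloro-3,7,11-trimethyldodeca-2,6,10-trien-1-yl acetate
Product: 13 (2E,6E,10R)-3,7,10,11-tetramethyldodeca-2,6,11-trien-1-ol, via methylated acetate 12 (not isolated)
Conditions: MeMgBr (1.3 equiv, added over 1 h), Cu(O2CC4H3S) (3 mol %), mirror-image phosphoramidite (3.3 mol %), CH2Cl2, −78 °C; then MeOH, K2CO3 (0.3 equiv), 20 °C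
Reagents that add atoms: methylmagnesium bromide, C[Mg]Br
Why: Cu-catalysed asymmetric allylic alkylation (SN2′) as in step 4, but with the mirror-image ligand, sets 10R; at −78 °C the primary chloride reacts much faster than the allylic acetate, which is then removed by K2CO3-catalysed transesterification in the same flask.

**Step 11**
Reactants: 13 (2E,6E,10R)-3,7,10,11-tetramethyldodeca-2,6,11-trien-1-ol
Product: 14 (3S,6E,10R)-3,7,10,11-tetramethyldodeca-6,11-dien-1-ol
Conditions: H2 (30 atm), Ru(OAc)2[(R)-BINAP] (0.5 mol %), MeOH–H2O 95:5, 20 °C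
Reagents that add atoms: none
Why: Noyori hydroxyl-directed asymmetric hydrogenation reduces only the allylic alcohol alkene, and (R)-BINAP on an E-allylic alcohol gives 3S (as geraniol gives (S)-citronellol), while the undirected tri- and 1,1-disubstituted alkenes are not reduced.

**Step 12**
Reactants: 14 (3S,6E,10R)-3,7,10,11-tetramethyldodeca-6,11-dien-1-ol
Product: 15 (3S,6E,10R)-3,7,10,11-tetramethyldodeca-6,11-dienal
Conditions: PhI(OAc)2 (1.1 equiv), TEMPO (10 mol %), CH2Cl2, 20 °C
Reagents that add atoms: none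
Why: TEMPO-catalysed oxidation with PhI(OAc)2 stops at the aldehyde without strong acid or base, and the methyl stereocentre is β to the carbonyl so it cannot epimerise.

**Step 13**
Reactants: 15 (3S,6E,10R)-3,7,10,11-tetramethyldodeca-6,11-dienal
Product: 17 (3S,6E,10R)-3,7,10,11-tetramethyldodeca-6,11-dien-1-yne, via alkenyl nonaflate 16 (not isolated)
Conditions: C4F9SO2F (1.3 equiv), phosphazene base P2-Et (2.6 equiv), DMF, −30 to 20 °C
Reagents that add atoms: none
Why: One-flask alkyne synthesis from an enolisable aldehyde (Lyapkalo–Reissig method): the phosphazene base forms the enolate, which is O-sulfonylated to the alkenyl nonaflate, and a second equivalent of base effects β-elimination to the terminal alkyne with no change in carbon count and without deprotonating the C3 stereocentre.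

**Step 14**
Reactants: 17 (3S,6E,10R)-3,7,10,11-tetramethyldodeca-6,11-dien-1-yne; 8 diethyl (2E)-3-methyl-5-[(1S,3S)-2,2,3-trimethyl-6-methylidenecyclohexyl]pent-2-en-1-yl phosphate
Product: 19 (2S,6S)-2-[(3S,4E,6S,9E,13R)-3-ethenyl-3,6,10,13,14-pentamethylpentadeca-4,9,14-trien-1-yl]-1,1,6-trimethyl-3-methylidenecyclohexane (CNP0186101.1), via alkenylalane 18 (not isolated)
Conditions: 17 (1.5 equiv), i-Bu2AlH (1.5 equiv), hexanes, 55 °C, 5 h; then 8 (1.0 equiv), CuCl2·2H2O (5 mol %), chiral sulfonate-bearing N-heterocyclic carbene (5.5 mol %, from its imidazolinium salt, antipode giving the S quaternary centre), THF, −15 °C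
Reagents that add atoms: none
Why: Thermal syn-hydroalumination of the terminal alkyne gives the E-alkenylalane, whose alkenyl group the chiral NHC–copper catalyst delivers to the γ-carbon of the E-trisubstituted allylic phosphate (enantioselective SN2′ allylic substitution, as used for bakuchiol), creating the quaternary stereocentre (S, set by the catalyst because the existing stereocentres are remote) together with the vinyl group and the E-1,2-disubstituted alkene.

**Compound list**
1 | nerylacetone, (5Z)-6,10-dimethylundeca-5,9-dien-2-one | CC(=O)CC/C=C(/C)CCC=C(C)C | starting material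
2 | ethyl (2E,6Z)-3,7,11-trimethyldodeca-2,6,10-trienoate | CCOC(=O)/C=C(\C)CC/C=C(/C)CCC=C(C)C | intermediate
3 | ethyl (2E,6Z,10E)-12-hydroxy-3,7,11-trimethyldodeca-2,6,10-trienoate | CCOC(=O)/C=C(\C)CC/C=C(/C)CC/C=C(\C)CO | intermediate
4 | ethyl (2E,6Z,10E)-12-chloro-3,7,11-trimethyldodeca-2,6,10-trienoate | CCOC(=O)/C=C(\C)CC/C=C(/C)CC/C=C(\C)CCl | intermediate
5 | ethyl (2E,6Z,10S)-3,7,10,11-tetramethyldodeca-2,6,11-trienoate | CCOC(=O)/C=C(\C)CC/C=C(/C)CC[C@H](C)C(=C)C | intermediate
6 | ethyl (2E)-3-methyl-5-[(1S,3S)-2,2,3-trimethyl-6-methylidenecyclohexyl]pent-2-enoate | CCOC(=O)/C=C(\C)CC[C@H]1C(=C)CC[C@H](C)C1(C)C | intermediate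
7 | (2E)-3-methyl-5-[(1S,3S)-2,2,3-trimethyl-6-methylidenecyclohexyl]pent-2-en-1-ol | OC/C=C(\C)CC[C@H]1C(=C)CC[C@H](C)C1(C)C | intermediate
8 | diethyl (2E)-3-methyl-5-[(1S,3S)-2,2,3-trimethyl-6-methylidenecyclohexyl]pent-2-en-1-yl phosphate | CCOP(=O)(OCC)OC/C=C(\C)CC[C@H]1C(=C)CC[C@H](C)C1(C)C | intermediate
9 | (2E,6E)-farnesyl acetate, (2E,6E)-3,7,11-trimethyldodeca-2,6,10-trien-1-yl acetate | CC(=O)OC/C=C(\C)CC/C=C(\C)CCC=C(C)C | starting material
10 | (2E,6E,10E)-12-hydroxy-3,7,11-trimethyldodeca-2,6,10-trien-1-yl acetate | CC(=O)OC/C=C(\C)CC/C=C(\C)CC/C=C(\C)CO | intermediate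
11 | (2E,6E,10E)-12-chloro-3,7,11-trimethyldodeca-2,6,10-trien-1-yl acetate | CC(=O)OC/C=C(\C)CC/C=C(\C)CC/C=C(\C)CCl | intermediate
12 | (2E,6E,10R)-3,7,10,11-tetramethyldodeca-2,6,11-trien-1-yl acetate | CC(=O)OC/C=C(\C)CC/C=C(\C)CC[C@@H](C)C(=C)C | intermediate (not isolated)
13 | (2E,6E,10R)-3,7,10,11-tetramethyldodeca-2,6,11-trien-1-ol | OC/C=C(\C)CC/C=C(\C)CC[C@@H](C)C(=C)C | intermediate
14 | (3S,6E,10R)-3,7,10,11-tetramethyldodeca-6,11-dien-1-ol | OCC[C@@H](C)CC/C=C(\C)CC[C@@H](C)C(=C)C | intermediate
15 | (3S,6E,10R)-3,7,10,11-tetramethyldodeca-6,11-dienal | O=CC[C@@H](C)CC/C=C(\C)CC[C@@H](C)C(=C)C | intermediate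
16 | (3S,6E,10R)-3,7,10,11-tetramethyldodeca-1,6,11-trien-1-yl nonafluorobutane-1-sulfonate (1E/1Z mixture) | FC(F)(F)C(F)(F)C(F)(F)C(F)(F)S(=O)(=O)OC=C[C@@H](C)CC/C=C(\C)CC[C@@H](C)C(=C)C | intermediate (not isolated)
17 | (3S,6E,10R)-3,7,10,11-tetramethyldodeca-6,11-dien-1-yne | C#C[C@@H](C)CC/C=C(\C)CC[C@@H](C)C(=C)C | intermediate
18 | [(1E,3S,6E,10R)-3,7,10,11-tetramethyldodeca-1,6,11-trien-1-yl]bis(2-methylpropyl)alumane | CC(C)C[Al](CC(C)C)/C=C/[C@@H](C)CC/C=C(\C)CC[C@@H](C)C(=C)C | intermediate (not isolated)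
19 | (2S,6S)-2-[(3S,4E,6S,9E,13R)-3-ethenyl-3,6,10,13,14-pentamethylpentadeca-4,9,14-trien-1-yl]-1,1,6-trimethyl-3-methylidenecyclohexane (CNP0186101.1) | C=C[C@@](C)(/C=C/[C@@H](C)CC/C=C(\C)CC[C@@H](C)C(=C)C)CC[C@H]1C(=C)CC[C@H](C)C1(C)C | target

**Step count and risks**
Total steps: 14 (steps 1–7 ring half, steps 8–13 open-chain half, step 14 union). Longest linear sequence: 8 steps (steps 1–7, then 14). The four catalyst-controlled events (steps 4, 10, 11, 14) each leave a few percent of the wrong isomer; these are best removed at the alcohol stages 7 and 14 and after step 5, before the hydrocarbon target is reached.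

Step 5 is the most likely to fail. The 6-endo closure must outrun return of an H atom to cobalt; return from C10–H would give the achiral tetrasubstituted alkene, a dead end. The exocyclic alkene of 6 can re-enter the cycle and drift to the endocyclic isomer, and any boat closure lowers the trans:cis ratio. The fallback sets out from 5 and uses the two-electron (cationic) manifold. SnCl4 with one equivalent of HCl in CH2Cl2 at −78 °C protonates the isopropenyl group, the tertiary cation closes through the same chair, and the ring cation is captured by chloride to give ethyl (2E)-5-[(1R,3S)-6-chloro-2,2,3,6-tetramethylcyclohexyl]-3-methylpent-2-enoate F1 (both C6 epimers). Hofmann-selective dehydrochlorination with KOtBu in DMSO at 20 °C then comes back to the route at 6.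

Step 14 is second. The phosphate is all-alkyl and the alkenyl group is branched at its allylic carbon, so the enantiomer ratio at the quaternary centre, the SN2′:SN2 ratio and competing isobutyl transfer are all less secure than in the aryl cases. The fallback reverses the polarity and sets out from 7 and 17. Alcohol 7 with B2pin2 and [Pd(MeCN)4](BF4)2 in DMSO–MeOH gives 4,4,5,5-tetramethyl-2-{(2E)-3-methyl-5-[(1S,3S)-2,2,3-trimethyl-6-methylidenecyclohexyl]pent-2-en-1-yl}-1,3,2-dioxaborolane F5. Alkyne 17 with Cp2Zr(H)Cl and then I2 gives (1E,3S,6E,10R)-1-iodo-3,7,10,11-tetramethyldodeca-1,6,11-triene F6. A γ-selective, enantioselective Suzuki–Miyaura coupling of the two (Pd(OAc)2, chiral bisphosphine, KOH, THF–H2O) comes back to the route at 19.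

Step 4 is third. A γ-alkyl, β-methyl allylic chloride with MeMgBr is at the edge of the reported scope, so the SN2′:SN2 ratio and the enantiomer ratio may be lower than for cinnamyl-type substrates. The fallback sets out from 3 and sets the stereocentre by epoxide chemistry. Sharpless asymmetric epoxidation (Ti(OiPr)4, D-(−)-diethyl tartrate, t-BuOOH, CH2Cl2, −20 °C) gives ethyl (2E,6Z,10R,11R)-10,11-epoxy-12-hydroxy-3,7,11-trimethyldodeca-2,6-dienoate F2. Me2CuLi in Et2O at −20 °C opens the epoxide at the less hindered C10 with inversion to give ethyl (2E,6Z,10S,11S)-11,12-dihydroxy-3,7,10,11-tetramethyldodeca-2,6-dienoate F3. Thiocarbonyldiimidazole in toluene at 80 °C gives ethyl (2E,6Z,10S)-3,7-dimethyl-10-[(4S)-4-methyl-2-sulfanylidene-1,3-dioxolan-4-yl]undeca-2,6-dienoate F4, and Corey–Winter deoxygenation with P(OMe)3 at 110 °C comes back to the route at 5.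

**Further compounds**
F1 | step 5 | ethyl (2E)-5-[(1R,3S)-6-chloro-2,2,3,6-tetramethylcyclohexyl]-3-methylpent-2-enoate | CCOC(=O)/C=C(\C)CC[C@H]1C(C)(Cl)CC[C@H](C)C1(C)C
F2 | step 4 | ethyl (2E,6Z,10R,11R)-10,11-epoxy-12-hydroxy-3,7,11-trimethyldodeca-2,6-dienoate | CCOC(=O)/C=C(\C)CC/C=C(/C)CC[C@H]1O[C@]1(C)CO
F3 | step 4 | ethyl (2E,6Z,10S,11S)-11,12-dihydroxy-3,7,10,11-tetramethyldodeca-2,6-dienoate | CCOC(=O)/C=C(\C)CC/C=C(/C)CC[C@H](C)[C@](C)(O)CO
F4 | step 4 | ethyl (2E,6Z,10S)-3,7-dimethyl-10-[(4S)-4-methyl-2-sulfanylidene-1,3-dioxolan-4-yl]undeca-2,6-dienoate | CCOC(=O)/C=C(\C)CC/C=C(/C)CC[C@H](C)[C@]1(C)OC(=S)OC1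
F5 | step 14 | 4,4,5,5-tetramethyl-2-{(2E)-3-methyl-5-[(1S,3S)-2,2,3-trimethyl-6-methylidenecyclohexyl]pent-2-en-1-yl}-1,3,2-dioxaborolane | CC1(C)OB(C/C=C(\C)CC[C@H]2C(=C)CC[C@H](C)C2(C)C)OC1(C)C
F6 | step 14 | (1E,3S,6E,10R)-1-iodo-3,7,10,11-tetramethyldodeca-1,6,11-triene | I/C=C/[C@@H](C)CC/C=C(\C)CC[C@@H](C)C(=C)C
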